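**Retrosynthetic overview**

1. Maklamicin 51 ⇐ O-demethylation/desilylation of macrocycle 49 ⇐ ring-closing metathesis (11-membered ring, E-alkene) of diene ketone 48 ⇐ oxidation of the adduct of lithiated spirotetronate 46 (from 45) with decalin aldehyde 16.
2. Decalin 16 (rings A and B formed together) ⇐ α-methylation of 15 ⇐ organocatalytic intramolecular Diels–Alder reaction of tetraenal 14 ⇐ Wittig/Julia–Kocienski assembly from ester 4 (asymmetric conjugate addition) and sulfone 10 (asymmetric allylic alkylation).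
3. Spirotetronate 45 ⇐ tetronate ring built on the ethynyl carbinol of cyclohexene 42 ⇐ cyclohexene ring by intramolecular aldol condensation of dialdehyde 39.
4. Key disconnection: aldehyde 37 with two adjacent fully substituted carbons ⇐ semipinacol 1,2-shift of epoxy silyl ether 36 (the carbinol carbon moves from the epoxide CH to the tertiary epoxide carbon) ⇐ chelation-controlled ethynylation of epoxy ketone 33 ⇐ lactone 24 + alkenyl iodide 27.
5. Ring order: δ-lactone template 20 → decalin rings A/B (15) and, separately, cyclohexene (40) → tetronate (45) → 11-membered carbocycle (49).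

Assumption: the target is taken exactly as the SMILES defines it (ring A methyl cis to H-4a, i.e. axial); each ligand or catalyst antipode named is the one expected from the parent precedent and would be exchanged for its mirror image if the sense proved opposite.

**Decalin aldehyde 16**

Step 1
Reactants: 1 2-(2-bromoethyl)-1,3-dioxolane; 2 methyl (2E)-but-2-enoate
Product: 4 methyl (3S)-5-(1,3-dioxolan-2-yl)-3-methylpentanoate, via Grignard reagent 3 (not isolated)
Conditions: Mg, THF, 30 °C; then 2, CuI (2 mol%), Tol-BINAP (3 mol%, antipode giving 3S), t-BuOMe, −40 °C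
Reagents that add atoms: none
Why: Copper-catalysed asymmetric conjugate addition of a Grignard reagent to an (E)-enoate; the CuI–Tol-BINAP complex delivers the alkyl group to one face of C3 and sets the methyl-bearing centre that becomes C6 of the decalin.

Step 2
Reactants: 4 methyl (3S)-5-(1,3-dioxolan-2-yl)-3-methylpentanoate
Product: 5 (3S)-5-(1,3-dioxolan-2-yl)-3-methylpentanal
Conditions: i-Bu2AlH, CH2Cl2, −78 °C; Rochelle salt work-up
Reagents that add atoms: none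
Why: Partial ester reduction through a tetrahedral aluminium hemiacetal that is stable at −78 °C; the β-stereocentre cannot epimerise.

Step 3
Reactants: 5 (3S)-5-(1,3-dioxolan-2-yl)-3-methylpentanal
Product: 6 (2E,5S)-7-(1,3-dioxolan-2-yl)-5-methylhept-2-enal
Conditions: Ph3P=CHCHO, toluene, 80 °C
Reagents that add atoms: (triphenylphosphoranylidene)acetaldehyde (O=CC=P(c1ccccc1)(c1ccccc1)c1ccccc1)
Why: Wittig olefination with a stabilised ylide gives the (E)-enal (two-carbon homologation).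

Step 4
Reactants: 7 (2E)-1,4-dibromobut-2-ene
Product: 8 (3R)-4-bromo-3-methylbut-1-ene
Conditions: MeMgBr, CuBr·SMe2 (1 mol%), Taniaphos (1.2 mol%, antipode giving 3R), CH2Cl2, −75 °C
Reagents that add atoms: methylmagnesium bromide (C[Mg]Br)
Why: Copper-catalysed asymmetric allylic alkylation (SN2′) of a symmetrical dibromide; the chiral copper–Taniaphos complex sets the methyl/vinyl centre that becomes the side-chain CH(CH3) stereocentre.

Step 5
Reactants: 8 (3R)-4-bromo-3-methylbut-1-ene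
Product: 10 5-{[(2R)-2-methylbut-3-en-1-yl]sulfonyl}-1-phenyl-1H-tetrazole, via thioether 9 (not isolated)
Conditions: 1-phenyl-1H-tetrazole-5-thiol, K2CO3, EtOH, 60 °C; then (NH4)6Mo7O24·4H2O (10 mol%), 30% H2O2, 0 °C → rt
Reagents that add atoms: 1-phenyl-1H-tetrazole-5-thiol (Sc1nnnn1-c1ccccc1); hydrogen peroxide (OO)
Why: SN2 thioetherification of the primary bromide followed by molybdate-catalysed S-oxidation (the terminal alkene is untouched); the stereocentre is not involved.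

Step 6
Reactants: 10 5-{[(2R)-2-methylbut-3-en-1-yl]sulfonyl}-1-phenyl-1H-tetrazole; 6 (2E,5S)-7-(1,3-dioxolan-2-yl)-5-methylhept-2-enal
Product: 12 2-[(3S,5E,7E,9R)-3,9-dimethylundeca-5,7,10-trien-1-yl]-1,3-dioxolane, via potassium sulfone anion 11 (not isolated)
Conditions: KN(SiMe3)2, DME, −60 °C; then 6, −60 °C → rt
Reagents that add atoms: none
Why: Julia–Kocienski olefination of an enal with a phenyltetrazolyl sulfone gives the new alkene E-selectively, completing the (E,E)-diene.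

Step 7
Reactants: 12 2-[(3S,5E,7E,9R)-3,9-dimethylundeca-5,7,10-trien-1-yl]-1,3-dioxolane
Product: 13 (4S,6E,8E,10R)-4,10-dimethyldodeca-6,8,11-trienal
Conditions: 1 M HCl, THF/H2O, rt
Reagents that add atoms: water (O)
Why: Acid hydrolysis of the dioxolane; the unconjugated triene and both stereocentres are stable to dilute acid.

Step 8
Reactants: 13 (4S,6E,8E,10R)-4,10-dimethyldodeca-6,8,11-trienal
Product: 14 (2E,6S,8E,10E,12R)-6,12-dimethyltetradeca-2,8,10,13-tetraenal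
Conditions: Ph3P=CHCHO, toluene, 70 °C
Reagents that add atoms: (triphenylphosphoranylidene)acetaldehyde (O=CC=P(c1ccccc1)(c1ccccc1)c1ccccc1)
Why: Wittig olefination with the stabilised ylide installs the (E)-enal dienophile.

Step 9
Reactants: 14 (2E,6S,8E,10E,12R)-6,12-dimethyltetradeca-2,8,10,13-tetraenal
Product: 15 (1S,2S,4aS,6S,8aR)-2-[(2R)-but-3-en-2-yl]-6-methyl-1,2,4a,5,6,7,8,8a-octahydronaphthalene-1-carbaldehyde
Conditions: (2R,5R)-5-benzyl-2-tert-butyl-3-methylimidazolidin-4-one·TfOH (20 mol%), MeCN/H2O (98:2), 5 °C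
Reagents that add atoms: none
Why: Iminium-catalysed intramolecular Diels–Alder reaction through the endo transition state gives the trans-fused decalin; the second-generation MacMillan catalyst opens the Si face of the enal β-carbon, setting C1, C2, C4a and C8a against the modest preference of the ring A methyl for the equatorial position.

Step 10
Reactants: 15 (1S,2S,4aS,6S,8aR)-2-[(2R)-but-3-en-2-yl]-6-methyl-1,2,4a,5,6,7,8,8a-octahydronaphthalene-1-carbaldehyde
Product: 16 (1S,2S,4aS,6S,8aR)-2-[(2R)-but-3-en-2-yl]-1,6-dimethyl-1,2,4a,5,6,7,8,8a-octahydronaphthalene-1-carbaldehyde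
Conditions: KOt-Bu, MeI, THF, −20 °C
Reagents that add atoms: iodomethane (CI)
Why: C-Methylation of the aldehyde potassium enolate; 1,3-allylic strain holds the C2 side chain pseudoaxial, so MeI enters anti to it and the quaternary C1 is formed with methyl cis to H-4a.

**Spirotetronate 45**

Step 11
Reactants: 17 (2R)-pent-4-en-2-ol; 18 prop-2-enoyl chloride
Product: 19 (2R)-pent-4-en-2-yl prop-2-enoate
Conditions: Et3N, DMAP (cat.), CH2Cl2, 0 °C
Reagents that add atoms: none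
Why: O-Acylation of the chiral-pool alcohol; the carbinol centre (later the side-chain CH–OH) is untouched.

Step 12
Reactants: 19 (2R)-pent-4-en-2-yl prop-2-enoate
Product: 20 (6R)-6-methyl-5,6-dihydro-2H-pyran-2-one
Conditions: second-generation Grubbs catalyst (H2IMes)(PCy3)Cl2Ru=CHPh (2 mol%), CH2Cl2 (0.02 M), 40 °C
Reagents that add atoms: none
Why: Ring-closing metathesis of the acrylate to the six-membered unsaturated lactone, driven by loss of ethene.

Step 13
Reactants: 20 (6R)-6-methyl-5,6-dihydro-2H-pyran-2-one; 21 ethenylmagnesium bromide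
Product: 22 (4R,6R)-4-ethenyl-6-methyloxan-2-one
Conditions: CuBr·SMe2 (10 mol%), THF, −78 → −40 °C
Reagents that add atoms: none
Why: Copper-catalysed conjugate addition; the vinyl group enters axially anti to the C6 methyl of the half-chair lactone, giving the 4,6-trans product and setting the ring CH centre (C9 of the later spiro ring) from the pentenol centre.

Step 14
Reactants: 22 (4R,6R)-4-ethenyl-6-methyloxan-2-one
Product: 24 (4R,6R)-4-(2-hydroxyethyl)-6-methyloxan-2-one, via alkylborane 23 (not isolated)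
Conditions: 9-BBN, THF, 0 °C → rt; then 30% H2O2, pH 7 phosphate buffer, 0 °C
Reagents that add atoms: hydrogen peroxide (OO)
Why: Anti-Markovnikov hydroboration–oxidation of the only alkene; buffered oxidation spares the lactone.

Step 15
Reactants: 25 pent-1-en-4-yne
Product: 27 (1E)-1-iodo-2-methylpenta-1,4-diene, via alkenylalane 26 (not isolated)
Conditions: Me3Al, Cp2ZrCl2 (25 mol%), CH2Cl2, 0 °C → rt; then I2, THF, −30 °C
Reagents that add atoms: trimethylaluminium (C[Al](C)C); iodine (II)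
Why: Negishi zirconium-catalysed syn-carboalumination of the terminal alkyne, then iodinolysis with retention, gives the (E)-trisubstituted alkenyl iodide (iodine cis to methyl).

Step 16
Reactants: 27 (1E)-1-iodo-2-methylpenta-1,4-diene; 24 (4R,6R)-4-(2-hydroxyethyl)-6-methyloxan-2-one
Product: 29 (4E,8R,10R)-10-hydroxy-8-(2-hydroxyethyl)-4-methylundeca-1,4-dien-6-one, via alkenyllithium 28 (not isolated)
Conditions: t-BuLi (2 equiv per 27), Et2O, −78 °C; then 24 (0.45 equiv), THF, −78 °C; aq. NH4Cl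
Reagents that add atoms: none
Why: Iodine–lithium exchange and mono-addition to the lactone carbonyl (the lithium lactolate survives at −78 °C; one equivalent of 28 is spent on the free hydroxyl) open the ring to the (E)-enone with alkene geometry retained.

Step 17
Reactants: 29 (4E,8R,10R)-10-hydroxy-8-(2-hydroxyethyl)-4-methylundeca-1,4-dien-6-one
Product: 30 (4E,8R,10R)-4-methyl-10-[(triethylsilyl)oxy]-8-{2-[(triethylsilyl)oxy]ethyl}undeca-1,4-dien-6-one
Conditions: Et3SiCl, imidazole, DMF, 0 °C → rt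
Reagents that add atoms: chlorotriethylsilane (CC[Si](Cl)(CC)CC)
Why: Silylation of both hydroxyls; it also draws any cyclic hemiketal into the open-chain ketone.

Step 18
Reactants: 30 (4E,8R,10R)-4-methyl-10-[(triethylsilyl)oxy]-8-{2-[(triethylsilyl)oxy]ethyl}undeca-1,4-dien-6-one
Product: 31 (4E,6R,8S,10R)-4-methyl-10-[(triethylsilyl)oxy]-8-{2-[(triethylsilyl)oxy]ethyl}undeca-1,4-dien-6-ol
Conditions: (S)-2-methyl-CBS-oxazaborolidine (20 mol%), catecholborane, toluene, −78 °C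
Reagents that add atoms: none
Why: Corey–Bakshi–Shibata reduction of an enone with the alkenyl group as the large substituent gives the (6R)-allylic alcohol; catecholborane at −78 °C leaves the terminal alkenes alone.

Step 19
Reactants: 31 (4E,6R,8S,10R)-4-methyl-10-[(triethylsilyl)oxy]-8-{2-[(triethylsilyl)oxy]ethyl}undeca-1,4-dien-6-ol
Product: 32 (1R,3S,5R)-1-[(2S,3S)-3-methyl-3-(prop-2-en-1-yl)oxiran-2-yl]-5-[(triethylsilyl)oxy]-3-{2-[(triethylsilyl)oxy]ethyl}hexan-1-ol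
Conditions: mCPBA, NaHCO3, CH2Cl2, −20 °C
Reagents that add atoms: 3-chloroperoxybenzoic acid (OOC(=O)c1cccc(Cl)c1)
Why: Hydroxyl-directed peracid epoxidation; 1,3-allylic strain with the cis methyl holds the carbinol H in the alkene plane, so oxygen arrives syn to OH (threo) and fixes both epoxide centres, while the trisubstituted allylic alkene reacts far faster than the monosubstituted one.

Step 20
Reactants: 32 (1R,3S,5R)-1-[(2S,3S)-3-methyl-3-(prop-2-en-1-yl)oxiran-2-yl]-5-[(triethylsilyl)oxy]-3-{2-[(triethylsilyl)oxy]ethyl}hexan-1-ol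
Product: 33 (3R,5R)-1-[(2R,3S)-3-methyl-3-(prop-2-en-1-yl)oxiran-2-yl]-5-[(triethylsilyl)oxy]-3-{2-[(triethylsilyl)oxy]ethyl}hexan-1-one
Conditions: Dess–Martin periodinane, NaHCO3, CH2Cl2, rt
Reagents that add atoms: none
Why: Dess–Martin oxidation to the α,β-epoxy ketone under buffered conditions; the epoxide centres are retained.

Step 21
Reactants: 33 (3R,5R)-1-[(2R,3S)-3-methyl-3-(prop-2-en-1-yl)oxiran-2-yl]-5-[(triethylsilyl)oxy]-3-{2-[(triethylsilyl)oxy]ethyl}hexan-1-one; 34 ethynylmagnesium bromide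
Product: 36 (3R,5R,7R)-3-[(2R,3S)-3-methyl-3-(prop-2-en-1-yl)oxiran-2-yl]-7-[(triethylsilyl)oxy]-5-{2-[(triethylsilyl)oxy]ethyl}-3-[(trimethylsilyl)oxy]oct-1-yne, via magnesium alkoxide 35 (not isolated)
Conditions: CH2Cl2/THF, −78 → −30 °C; then Me3SiCl, Et3N, DMAP (cat.), −78 °C → rt
Reagents that add atoms: chlorotrimethylsilane (C[Si](C)(C)Cl)
Why: Chelation-controlled Grignard addition (Cram cyclic model: Mg bridges the carbonyl and epoxide oxygens, ethynyl attacks from the epoxide C–H side) sets the tertiary carbinol that becomes the spiro centre; the alkoxide is silylated in the same flask.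

Step 22
Reactants: 36 (3R,5R,7R)-3-[(2R,3S)-3-methyl-3-(prop-2-en-1-yl)oxiran-2-yl]-7-[(triethylsilyl)oxy]-5-{2-[(triethylsilyl)oxy]ethyl}-3-[(trimethylsilyl)oxy]oct-1-yne
Product: 37 (2S,3R,5R,7R)-3-ethynyl-2-methyl-2-(prop-2-en-1-yl)-7-[(triethylsilyl)oxy]-5-{2-[(triethylsilyl)oxy]ethyl}-3-[(trimethylsilyl)oxy]octanal
Conditions: MeAl(OC6H2-4-Br-2,6-t-Bu2)2 (MABR, 30 mol%), CH2Cl2, −78 → −40 °C
Reagents that add atoms: none
Why: Proposed new method: the bulky aluminium Lewis acid binds the epoxide oxygen and ionises the tertiary C–O bond, and the fully substituted propargylic α-siloxy carbon shifts from the epoxide CH to the tertiary carbon anti to the leaving oxygen (inversion there, retention in the migrating carbon) while the epoxide CH becomes the aldehyde, which joins the two adjacent fully substituted carbons with relative configuration taken from the epoxide; the closest known reaction is the MABR-promoted semipinacol rearrangement of epoxy silyl ethers to β-siloxy aldehydes, known only for primary and secondary siloxyalkyl migrating groups.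

Step 23
Reactants: 37 (2S,3R,5R,7R)-3-ethynyl-2-methyl-2-(prop-2-en-1-yl)-7-[(triethylsilyl)oxy]-5-{2-[(triethylsilyl)oxy]ethyl}-3-[(trimethylsilyl)oxy]octanal
Product: 39 (2S,3R,5R,7R)-3-ethynyl-2-methyl-5-(2-oxoethyl)-2-(prop-2-en-1-yl)-7-[(triethylsilyl)oxy]-3-[(trimethylsilyl)oxy]octanal, via alkoxysulfonium chloride 38 (not isolated)
Conditions: (COCl)2, DMSO, CH2Cl2, −78 → −30 °C; then Et3N, −78 → 0 °C
Reagents that add atoms: none
Why: Swern oxidation that cleaves and oxidises the primary triethylsilyl ether directly; the secondary triethylsilyl and the hindered tertiary trimethylsilyl ethers survive.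

Step 24
Reactants: 39 (2S,3R,5R,7R)-3-ethynyl-2-methyl-5-(2-oxoethyl)-2-(prop-2-en-1-yl)-7-[(triethylsilyl)oxy]-3-[(trimethylsilyl)oxy]octanal
Product: 40 (3R,4R,6R)-4-ethynyl-3-methyl-3-(prop-2-en-1-yl)-6-{(2R)-2-[(triethylsilyl)oxy]propyl}-4-[(trimethylsilyl)oxy]cyclohex-1-ene-1-carbaldehyde
Conditions: Bn2NH·CF3CO2H (30 mol%), toluene, 50 °C
Reagents that add atoms: none
Why: Intramolecular aldol condensation under amine-salt catalysis; only the CH2CHO aldehyde can form an enamine and the non-enolisable neopentyl aldehyde is the acceptor, so a single cyclohexene carbaldehyde forms with no new stereocentre.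

Step 25
Reactants: 40 (3R,4R,6R)-4-ethynyl-3-methyl-3-(prop-2-en-1-yl)-6-{(2R)-2-[(triethylsilyl)oxy]propyl}-4-[(trimethylsilyl)oxy]cyclohex-1-ene-1-carbaldehyde
Product: 41 [(3R,4R,6R)-4-ethynyl-3-methyl-3-(prop-2-en-1-yl)-6-{(2R)-2-[(triethylsilyl)oxy]propyl}-4-[(trimethylsilyl)oxy]cyclohex-1-en-1-yl]methanol
Conditions: NaBH4, MeOH/THF, −40 °C
Reagents that add atoms: none
Why: 1,2-Reduction of the enal to the allylic alcohol.

Step 26
Reactants: 41 [(3R,4R,6R)-4-ethynyl-3-methyl-3-(prop-2-en-1-yl)-6-{(2R)-2-[(triethylsilyl)oxy]propyl}-4-[(trimethylsilyl)oxy]cyclohex-1-en-1-yl]methanol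
Product: 42 triethyl{[(3R,4R,6R)-4-ethynyl-3-methyl-3-(prop-2-en-1-yl)-6-{(2R)-2-[(triethylsilyl)oxy]propyl}-4-[(trimethylsilyl)oxy]cyclohex-1-en-1-yl]methoxy}silane
Conditions: Et3SiCl, imidazole, CH2Cl2, 0 °C
Reagents that add atoms: chlorotriethylsilane (CC[Si](Cl)(CC)CC)
Why: Silyl protection of the primary allylic alcohol for the organolithium and oxidation steps that follow.

Step 27
Reactants: 42 triethyl{[(3R,4R,6R)-4-ethynyl-3-methyl-3-(prop-2-en-1-yl)-6-{(2R)-2-[(triethylsilyl)oxy]propyl}-4-[(trimethylsilyl)oxy]cyclohex-1-en-1-yl]methoxy}silane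
Product: 45 (5S,6R,9R)-4-methoxy-6-methyl-6-(prop-2-en-1-yl)-8-{[(triethylsilyl)oxy]methyl}-9-{(2R)-2-[(triethylsilyl)oxy]propyl}-1-oxaspiro[4.5]deca-3,7-dien-2-one, via lithium acetylide 43 (not isolated), via ynoate 44 (not isolated)
Conditions: n-BuLi, THF, −78 °C; then ClCO2Me, −78 → −20 °C; then NaOMe, MeOH, 0 °C → rt
Reagents that add atoms: methyl carbonochloridate (COC(=O)Cl); methanol (CO)
Why: Acetylide carboxylation, then methoxide removes the tertiary trimethylsilyl group, adds to the ynoate β-carbon and the freed alkoxide lactonises (tetronate annulation of a 4-hydroxy-2-ynoate); the spiro centre is carried over unchanged.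

**Union and macrocycle**

Step 28
Reactants: 45 (5S,6R,9R)-4-methoxy-6-methyl-6-(prop-2-en-1-yl)-8-{[(triethylsilyl)oxy]methyl}-9-{(2R)-2-[(triethylsilyl)oxy]propyl}-1-oxaspiro[4.5]deca-3,7-dien-2-one; 16 (1S,2S,4aS,6S,8aR)-2-[(2R)-but-3-en-2-yl]-1,6-dimethyl-1,2,4a,5,6,7,8,8a-octahydronaphthalene-1-carbaldehyde
Product: 47 3-{hydroxy[(1S,2S,4aS,6S,8aR)-2-[(2R)-but-3-en-2-yl]-1,6-dimethyl-1,2,4a,5,6,7,8,8a-octahydronaphthalen-1-yl]methyl} derivative of 45 (both carbinol epimers), via lithiated tetronate 46 (not isolated)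
Conditions: LiN(i-Pr)2, THF, −78 °C; then 16, −78 → −40 °C
Reagents that add atoms: none
Why: C3-lithiation of the methyl tetronate (vinylogous ester) and 1,2-addition to the non-enolisable aldehyde; the carbinol configuration is irrelevant because it is oxidised next.

Step 29
Reactants: 47 carbinol adduct (both epimers)
Product: 48 3-{[(1S,2S,4aS,6S,8aR)-2-[(2R)-but-3-en-2-yl]-1,6-dimethyl-1,2,4a,5,6,7,8,8a-octahydronaphthalen-1-yl]carbonyl} derivative of 45
Conditions: Dess–Martin periodinane, NaHCO3, CH2Cl2, rt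
Reagents that add atoms: none
Why: Dess–Martin oxidation of the hindered secondary alcohol gives the 3-acyl tetronate; both epimers converge.

Step 30
Reactants: 48 diene ketone
Product: 49 maklamicin 4-O-methyl ether bis(triethylsilyl) ether ((E)-alkene in the 11-membered ring)
Conditions: second-generation Grubbs catalyst (H2IMes)(PCy3)Cl2Ru=CHPh (15 mol%), toluene (0.5 mM), 80 °C
Reagents that add atoms: none
Why: Ring-closing metathesis of the allyl and but-3-en-2-yl termini closes the 11-membered carbocycle; reversible metathesis at 80 °C should settle on the (E)-alkene, taken to be the more stable isomer because it is the geometry of the natural ring.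

Step 31
Reactants: 49 maklamicin 4-O-methyl ether bis(triethylsilyl) ether
Product: 51 maklamicin (target), via lithium tetronate 50 (not isolated)
Conditions: LiCl, DMSO, 50 °C; then 1 M HCl, THF/H2O, 0 °C → rt
Reagents that add atoms: none
Why: SN2 O-demethylation of the vinylogous methyl ester by chloride, then acid hydrolysis of both triethylsilyl ethers; no stereocentre is touched.

**Compound list**

1 | 2-(2-bromoethyl)-1,3-dioxolane | BrCCC1OCCO1 | starting material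
2 | methyl (2E)-but-2-enoate | C/C=C/C(=O)OC | starting material
3 | [2-(1,3-dioxolan-2-yl)ethyl]magnesium bromide | Br[Mg]CCC1OCCO1 | intermediate
4 | methyl (3S)-5-(1,3-dioxolan-2-yl)-3-methylpentanoate | COC(=O)C[C@@H](C)CCC1OCCO1 | intermediate
5 | (3S)-5-(1,3-dioxolan-2-yl)-3-methylpentanal | O=CC[C@@H](C)CCC1OCCO1 | intermediate
6 | (2E,5S)-7-(1,3-dioxolan-2-yl)-5-methylhept-2-enal | O=C/C=C/C[C@@H](C)CCC1OCCO1 | intermediate
7 | (2E)-1,4-dibromobut-2-ene | BrC/C=C/CBr | starting material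
8 | (3R)-4-bromo-3-methylbut-1-ene | C=C[C@@H](C)CBr | intermediate
9 | 5-{[(2R)-2-methylbut-3-en-1-yl]sulfanyl}-1-phenyl-1H-tetrazole | C=C[C@@H](C)CSc1nnnn1-c1ccccc1 | intermediate
10 | 5-{[(2R)-2-methylbut-3-en-1-yl]sulfonyl}-1-phenyl-1H-tetrazole | C=C[C@@H](C)CS(=O)(=O)c1nnnn1-c1ccccc1 | intermediate
11 | potassium α-sulfonyl carbanion of 10 | C=C[C@@H](C)[CH-]S(=O)(=O)c1nnnn1-c1ccccc1.[K+] | intermediate
12 | 2-[(3S,5E,7E,9R)-3,9-dimethylundeca-5,7,10-trien-1-yl]-1,3-dioxolane | C=C[C@@H](C)/C=C/C=C/C[C@@H](C)CCC1OCCO1 | intermediate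
13 | (4S,6E,8E,10R)-4,10-dimethyldodeca-6,8,11-trienal | C=C[C@@H](C)/C=C/C=C/C[C@@H](C)CCC=O | intermediate
14 | (2E,6S,8E,10E,12R)-6,12-dimethyltetradeca-2,8,10,13-tetraenal | C=C[C@@H](C)/C=C/C=C/C[C@@H](C)CC/C=C/C=O | intermediate
15 | (1S,2S,4aS,6S,8aR)-2-[(2R)-but-3-en-2-yl]-6-methyl-1,2,4a,5,6,7,8,8a-octahydronaphthalene-1-carbaldehyde | C[C@H]1CC[C@@H]2[C@H](C=C[C@@H]([C@H](C)C=C)[C@H]2C=O)C1 | intermediate
16 | (1S,2S,4aS,6S,8aR)-2-[(2R)-but-3-en-2-yl]-1,6-dimethyl-1,2,4a,5,6,7,8,8a-octahydronaphthalene-1-carbaldehyde | C[C@H]1CC[C@@H]2[C@H](C=C[C@@H]([C@H](C)C=C)[C@@]2(C)C=O)C1 | intermediate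
17 | (2R)-pent-4-en-2-ol | C=CC[C@@H](C)O | starting material
18 | prop-2-enoyl chloride | C=CC(=O)Cl | starting material
19 | (2R)-pent-4-en-2-yl prop-2-enoate | C=CC[C@@H](C)OC(=O)C=C | intermediate
20 | (6R)-6-methyl-5,6-dihydro-2H-pyran-2-one | C[C@@H]1CC=CC(=O)O1 | intermediate
21 | ethenylmagnesium bromide | C=C[Mg]Br | starting material
22 | (4R,6R)-4-ethenyl-6-methyloxan-2-one | C=C[C@H](C[C@@H](C)O1)CC1=O | intermediate
23 | (4R,6R)-4-[2-(9-borabicyclo[3.3.1]nonan-9-yl)ethyl]-6-methyloxan-2-one | C1CCC2CCCC1B2CC[C@H](C[C@@H](C)O3)CC3=O | intermediate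
24 | (4R,6R)-4-(2-hydroxyethyl)-6-methyloxan-2-one | OCC[C@H](C[C@@H](C)O1)CC1=O | intermediate
25 | pent-1-en-4-yne | C=CCC#C | starting material
26 | dimethyl[(1E)-2-methylpenta-1,4-dien-1-yl]alumane | C=CC/C(C)=C/[Al](C)C | intermediate
27 | (1E)-1-iodo-2-methylpenta-1,4-diene | C=CC/C(C)=C/I | intermediate
28 | [(1E)-2-methylpenta-1,4-dien-1-yl]lithium | C=CC/C(C)=C/[Li] | intermediate
29 | (4E,8R,10R)-10-hydroxy-8-(2-hydroxyethyl)-4-methylundeca-1,4-dien-6-one | OCC[C@H](C[C@@H](C)O)CC(=O)/C=C(\C)CC=C | intermediate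
30 | (4E,8R,10R)-4-methyl-10-[(triethylsilyl)oxy]-8-{2-[(triethylsilyl)oxy]ethyl}undeca-1,4-dien-6-one | CC[Si](CC)(CC)OCC[C@H](C[C@@H](C)O[Si](CC)(CC)CC)CC(=O)/C=C(\C)CC=C | intermediate
31 | (4E,6R,8S,10R)-4-methyl-10-[(triethylsilyl)oxy]-8-{2-[(triethylsilyl)oxy]ethyl}undeca-1,4-dien-6-ol | CC[Si](CC)(CC)OCC[C@H](C[C@@H](C)O[Si](CC)(CC)CC)C[C@@H](O)/C=C(\C)CC=C | intermediate
32 | (1R,3S,5R)-1-[(2S,3S)-3-methyl-3-(prop-2-en-1-yl)oxiran-2-yl]-5-[(triethylsilyl)oxy]-3-{2-[(triethylsilyl)oxy]ethyl}hexan-1-ol | CC[Si](CC)(CC)OCC[C@H](C[C@@H](C)O[Si](CC)(CC)CC)C[C@@H](O)[C@@H]1O[C@@]1(C)CC=C | intermediate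
33 | (3R,5R)-1-[(2R,3S)-3-methyl-3-(prop-2-en-1-yl)oxiran-2-yl]-5-[(triethylsilyl)oxy]-3-{2-[(triethylsilyl)oxy]ethyl}hexan-1-one | CC[Si](CC)(CC)OCC[C@H](C[C@@H](C)O[Si](CC)(CC)CC)CC(=O)[C@@H]1O[C@@]1(C)CC=C | intermediate
34 | ethynylmagnesium bromide | C#C[Mg]Br | starting material
35 | bromomagnesium alkoxide of the tertiary alcohol (36 with OMgBr in place of OSiMe3) | CC[Si](CC)(CC)OCC[C@H](C[C@@H](C)O[Si](CC)(CC)CC)C[C@@](O[Mg]Br)(C#C)[C@@H]1O[C@@]1(C)CC=C | intermediate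
36 | (3R,5R,7R)-3-[(2R,3S)-3-methyl-3-(prop-2-en-1-yl)oxiran-2-yl]-7-[(triethylsilyl)oxy]-5-{2-[(triethylsilyl)oxy]ethyl}-3-[(trimethylsilyl)oxy]oct-1-yne | CC[Si](CC)(CC)OCC[C@H](C[C@@H](C)O[Si](CC)(CC)CC)C[C@@](O[Si](C)(C)C)(C#C)[C@@H]1O[C@@]1(C)CC=C | intermediate
37 | (2S,3R,5R,7R)-3-ethynyl-2-methyl-2-(prop-2-en-1-yl)-7-[(triethylsilyl)oxy]-5-{2-[(triethylsilyl)oxy]ethyl}-3-[(trimethylsilyl)oxy]octanal | CC[Si](CC)(CC)OCC[C@H](C[C@@H](C)O[Si](CC)(CC)CC)C[C@@](O[Si](C)(C)C)(C#C)[C@](C)(CC=C)C=O | intermediate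
38 | alkoxydimethylsulfonium chloride of the primary alcohol of 37 (OSiEt3 replaced by OS+Me2 Cl−; other centres as in 37) | C[S+](C)OCC[C@H](C[C@@H](C)O[Si](CC)(CC)CC)C[C@@](O[Si](C)(C)C)(C#C)[C@](C)(CC=C)C=O.[Cl-] | intermediate
39 | (2S,3R,5R,7R)-3-ethynyl-2-methyl-5-(2-oxoethyl)-2-(prop-2-en-1-yl)-7-[(triethylsilyl)oxy]-3-[(trimethylsilyl)oxy]octanal | O=CC[C@H](C[C@@H](C)O[Si](CC)(CC)CC)C[C@@](O[Si](C)(C)C)(C#C)[C@](C)(CC=C)C=O | intermediate
40 | (3R,4R,6R)-4-ethynyl-3-methyl-3-(prop-2-en-1-yl)-6-{(2R)-2-[(triethylsilyl)oxy]propyl}-4-[(trimethylsilyl)oxy]cyclohex-1-ene-1-carbaldehyde | C=CC[C@]1(C)C=C(C=O)[C@H](C[C@@H](C)O[Si](CC)(CC)CC)C[C@@]1(O[Si](C)(C)C)C#C | intermediate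
41 | [(3R,4R,6R)-4-ethynyl-3-methyl-3-(prop-2-en-1-yl)-6-{(2R)-2-[(triethylsilyl)oxy]propyl}-4-[(trimethylsilyl)oxy]cyclohex-1-en-1-yl]methanol | C=CC[C@]1(C)C=C(CO)[C@H](C[C@@H](C)O[Si](CC)(CC)CC)C[C@@]1(O[Si](C)(C)C)C#C | intermediate
42 | triethyl{[(3R,4R,6R)-4-ethynyl-3-methyl-3-(prop-2-en-1-yl)-6-{(2R)-2-[(triethylsilyl)oxy]propyl}-4-[(trimethylsilyl)oxy]cyclohex-1-en-1-yl]methoxy}silane | C=CC[C@]1(C)C=C(CO[Si](CC)(CC)CC)[C@H](C[C@@H](C)O[Si](CC)(CC)CC)C[C@@]1(O[Si](C)(C)C)C#C | intermediate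
43 | lithium acetylide of 42 (C≡CLi in place of C≡CH) | C=CC[C@]1(C)C=C(CO[Si](CC)(CC)CC)[C@H](C[C@@H](C)O[Si](CC)(CC)CC)C[C@@]1(O[Si](C)(C)C)C#C[Li] | intermediate
44 | methyl prop-2-ynoate derived from 42 (C≡C–CO2CH3 in place of C≡CH) | C=CC[C@]1(C)C=C(CO[Si](CC)(CC)CC)[C@H](C[C@@H](C)O[Si](CC)(CC)CC)C[C@@]1(O[Si](C)(C)C)C#CC(=O)OC | intermediate
45 | (5S,6R,9R)-4-methoxy-6-methyl-6-(prop-2-en-1-yl)-8-{[(triethylsilyl)oxy]methyl}-9-{(2R)-2-[(triethylsilyl)oxy]propyl}-1-oxaspiro[4.5]deca-3,7-dien-2-one | C=CC[C@]1(C)C=C(CO[Si](CC)(CC)CC)[C@H](C[C@@H](C)O[Si](CC)(CC)CC)C[C@]12OC(=O)C=C2OC | intermediate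
46 | 3-lithio derivative of 45 | C=CC[C@]1(C)C=C(CO[Si](CC)(CC)CC)[C@H](C[C@@H](C)O[Si](CC)(CC)CC)C[C@]12OC(=O)C([Li])=C2OC | intermediate
47 | 3-{hydroxy[(1S,2S,4aS,6S,8aR)-2-[(2R)-but-3-en-2-yl]-1,6-dimethyl-1,2,4a,5,6,7,8,8a-octahydronaphthalen-1-yl]methyl} derivative of 45 (both carbinol epimers) | C[C@H]1CC[C@@H]2[C@H](C=C[C@@H]([C@H](C)C=C)[C@@]2(C)C(O)C2=C(OC)[C@@]3(C[C@@H](C[C@@H](C)O[Si](CC)(CC)CC)C(CO[Si](CC)(CC)CC)=C[C@@]3(C)CC=C)OC2=O)C1 | intermediate
48 | 3-{[(1S,2S,4aS,6S,8aR)-2-[(2R)-but-3-en-2-yl]-1,6-dimethyl-1,2,4a,5,6,7,8,8a-octahydronaphthalen-1-yl]carbonyl} derivative of 45 | C[C@H]1CC[C@@H]2[C@H](C=C[C@@H]([C@H](C)C=C)[C@@]2(C)C(=O)C2=C(OC)[C@@]3(C[C@@H](C[C@@H](C)O[Si](CC)(CC)CC)C(CO[Si](CC)(CC)CC)=C[C@@]3(C)CC=C)OC2=O)C1 | intermediate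
49 | maklamicin 4-O-methyl ether bis(triethylsilyl) ether (tetronate OCH3; primary and secondary OSiEt3; (E)-alkene in the 11-membered ring; all centres as in 51) | C[C@H]1CC[C@@H]2[C@H](C=C[C@H]3[C@H](C)/C=C/C[C@]4(C)C=C(CO[Si](CC)(CC)CC)[C@H](C[C@@H](C)O[Si](CC)(CC)CC)C[C@]45OC(=O)C(=C5OC)C(=O)[C@@]23C)C1 | intermediate
50 | lithium tetronate of bis(triethylsilyl) maklamicin | [Li+].C[C@H]1CC[C@@H]2[C@H](C=C[C@H]3[C@H](C)/C=C/C[C@]4(C)C=C(CO[Si](CC)(CC)CC)[C@H](C[C@@H](C)O[Si](CC)(CC)CC)C[C@]45OC(=O)C(=C5[O-])C(=O)[C@@]23C)C1 | intermediate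
51 | maklamicin (CNP0189906.1) | C[C@H]1CC[C@@H]2[C@H](C=C[C@H]3[C@H](C)/C=C/C[C@]4(C)C=C(CO)[C@H](C[C@@H](C)O)C[C@]45OC(=O)C(=C5O)C(=O)[C@@]23C)C1 | target

**Totals**

Total step count: 31. Longest linear sequence: 20 steps (from 17 through steps 11–14 and 16–31).

**Three steps most likely to fail**

Step 22 (the proposed new semipinacol shift; hydride shift to a ketone or poor migration of the hindered carbon are the risks). The fallback uses only known chemistry and sets out from epoxy ketone 33. BF3·OEt2 in CH2Cl2 at −78 °C effects the long-established stereospecific 1,2-acyl shift of an α,β-epoxy ketone, with the same inversion at the tertiary carbon, to give keto aldehyde (2R,5R,7R)-2-methyl-3-oxo-2-(prop-2-en-1-yl)-7-[(triethylsilyl)oxy]-5-{2-[(triethylsilyl)oxy]ethyl}octanal F4. Swern oxidation of its primary silyl ether gives keto dialdehyde (2R,5S,7R)-2-methyl-3-oxo-5-(2-oxoethyl)-2-(prop-2-en-1-yl)-7-[(triethylsilyl)oxy]octanal F5. Bn2NH·CF3CO2H closes it to (3R,6R)-3-methyl-4-oxo-3-(prop-2-en-1-yl)-6-{(2R)-2-[(triethylsilyl)oxy]propyl}cyclohex-1-ene-1-carbaldehyde F6. NaBH4 at −78 °C reduces only the aldehyde to (2R,5R)-4-(hydroxymethyl)-2-methyl-2-(prop-2-en-1-yl)-5-{(2R)-2-[(triethylsilyl)oxy]propyl}cyclohex-3-en-1-one F7, and Et3SiCl/imidazole gives (2R,5R)-2-methyl-2-(prop-2-en-1-yl)-4-{[(triethylsilyl)oxy]methyl}-5-{(2R)-2-[(triethylsilyl)oxy]propyl}cyclohex-3-en-1-one F8. Addition of 34 to the ring ketone gives (1R,2R,5R)-1-ethynyl-2-methyl-2-(prop-2-en-1-yl)-4-{[(triethylsilyl)oxy]methyl}-5-{(2R)-2-[(triethylsilyl)oxy]propyl}cyclohex-3-en-1-ol F9, separated from its C1 epimer because facial control here is not assured. N-(Trimethylsilyl)imidazole then returns the route to 42.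

Step 9 (the catalyst must override the preference of the ring A methyl for the equatorial position; low diastereoselectivity is the risk). The fallback sets out from trienal 13. Horner–Wadsworth–Emmons reaction with diethyl [2-oxo-2-(2-oxo-1,3-oxazolidin-3-yl)ethyl]phosphonate (LiCl, i-Pr2NEt, MeCN) gives imide 3-[(2E,6S,8E,10E,12R)-6,12-dimethyltetradeca-2,8,10,13-tetraenoyl]-1,3-oxazolidin-2-one F1. The divalent copper complex [Cu(t-Bu-box)](SbF6)2 (antipode chosen for the same facial sense) binds the imide at two points and catalyses the endo cycloaddition with stronger facial control. This gives 3-{[(1S,2S,4aS,6S,8aR)-2-[(2R)-but-3-en-2-yl]-6-methyl-1,2,4a,5,6,7,8,8a-octahydronaphthalen-1-yl]carbonyl}-1,3-oxazolidin-2-one F2. LiBH4 gives [(1S,2S,4aS,6S,8aR)-2-[(2R)-but-3-en-2-yl]-6-methyl-1,2,4a,5,6,7,8,8a-octahydronaphthalen-1-yl]methanol F3, and Dess–Martin oxidation returns the route to 15.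

Step 30 (strained 11-membered ring with hindered alkene partners; E/Z mixtures or oligomers are the risks). The fallback sets out from 45 and 16 and forms the alkene first, then the ring at the acyl carbon. Lithiation of 45 (through 46) and quenching with I2 gives (5S,6R,9R)-3-iodo-4-methoxy-6-methyl-6-(prop-2-en-1-yl)-8-{[(triethylsilyl)oxy]methyl}-9-{(2R)-2-[(triethylsilyl)oxy]propyl}-1-oxaspiro[4.5]deca-3,7-dien-2-one F10. Cross-metathesis of F10 with 16 (second-generation Hoveyda–Grubbs catalyst, CH2Cl2, 40 °C) gives, after removal of any Z isomer, the (E)-alkene-linked iodotetronate decalin aldehyde F11. Nozaki–Hiyama–Kishi cyclisation (CrCl2, NiCl2 cat., DMSO/THF, high dilution) gives the macrocyclic secondary alcohol corresponding to 49 F12, and Dess–Martin oxidation returns the route to 49.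

**Further compounds**

F1 | step 9 | 3-[(2E,6S,8E,10E,12R)-6,12-dimethyltetradeca-2,8,10,13-tetraenoyl]-1,3-oxazolidin-2-one | C=C[C@@H](C)/C=C/C=C/C[C@@H](C)CC/C=C/C(=O)N1CCOC1=O
F2 | step 9 | 3-{[(1S,2S,4aS,6S,8aR)-2-[(2R)-but-3-en-2-yl]-6-methyl-1,2,4a,5,6,7,8,8a-octahydronaphthalen-1-yl]carbonyl}-1,3-oxazolidin-2-one | C[C@H]1CC[C@@H]2[C@H](C=C[C@@H]([C@H](C)C=C)[C@H]2C(=O)N2CCOC2=O)C1
F3 | step 9 | [(1S,2S,4aS,6S,8aR)-2-[(2R)-but-3-en-2-yl]-6-methyl-1,2,4a,5,6,7,8,8a-octahydronaphthalen-1-yl]methanol | C[C@H]1CC[C@@H]2[C@H](C=C[C@@H]([C@H](C)C=C)[C@H]2CO)C1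
F4 | step 22 | (2R,5R,7R)-2-methyl-3-oxo-2-(prop-2-en-1-yl)-7-[(triethylsilyl)oxy]-5-{2-[(triethylsilyl)oxy]ethyl}octanal | CC[Si](CC)(CC)OCC[C@H](C[C@@H](C)O[Si](CC)(CC)CC)CC(=O)[C@](C)(CC=C)C=O
F5 | step 22 | (2R,5S,7R)-2-methyl-3-oxo-5-(2-oxoethyl)-2-(prop-2-en-1-yl)-7-[(triethylsilyl)oxy]octanal | O=CC[C@H](C[C@@H](C)O[Si](CC)(CC)CC)CC(=O)[C@](C)(CC=C)C=O
F6 | step 22 | (3R,6R)-3-methyl-4-oxo-3-(prop-2-en-1-yl)-6-{(2R)-2-[(triethylsilyl)oxy]propyl}cyclohex-1-ene-1-carbaldehyde | C=CC[C@]1(C)C=C(C=O)[C@H](C[C@@H](C)O[Si](CC)(CC)CC)CC1=O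
F7 | step 22 | (2R,5R)-4-(hydroxymethyl)-2-methyl-2-(prop-2-en-1-yl)-5-{(2R)-2-[(triethylsilyl)oxy]propyl}cyclohex-3-en-1-one | C=CC[C@]1(C)C=C(CO)[C@H](C[C@@H](C)O[Si](CC)(CC)CC)CC1=O
F8 | step 22 | (2R,5R)-2-methyl-2-(prop-2-en-1-yl)-4-{[(triethylsilyl)oxy]methyl}-5-{(2R)-2-[(triethylsilyl)oxy]propyl}cyclohex-3-en-1-one | C=CC[C@]1(C)C=C(CO[Si](CC)(CC)CC)[C@H](C[C@@H](C)O[Si](CC)(CC)CC)CC1=O
F9 | step 22 | (1R,2R,5R)-1-ethynyl-2-methyl-2-(prop-2-en-1-yl)-4-{[(triethylsilyl)oxy]methyl}-5-{(2R)-2-[(triethylsilyl)oxy]propyl}cyclohex-3-en-1-ol | C=CC[C@]1(C)C=C(CO[Si](CC)(CC)CC)[C@H](C[C@@H](C)O[Si](CC)(CC)CC)C[C@@]1(O)C#C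
F10 | step 30 | (5S,6R,9R)-3-iodo-4-methoxy-6-methyl-6-(prop-2-en-1-yl)-8-{[(triethylsilyl)oxy]methyl}-9-{(2R)-2-[(triethylsilyl)oxy]propyl}-1-oxaspiro[4.5]deca-3,7-dien-2-one | C=CC[C@]1(C)C=C(CO[Si](CC)(CC)CC)[C@H](C[C@@H](C)O[Si](CC)(CC)CC)C[C@]12OC(=O)C(I)=C2OC
F11 | step 30 | (E)-alkene-linked iodotetronate decalin aldehyde (16 and F10 joined at their alkene termini with loss of ethene) | C[C@H]1CC[C@@H]2[C@H](C=C[C@@H]([C@H](C)/C=C/C[C@]3(C)C=C(CO[Si](CC)(CC)CC)[C@H](C[C@@H](C)O[Si](CC)(CC)CC)C[C@]34OC(=O)C(I)=C4OC)[C@@]2(C)C=O)C1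
F12 | step 30 | macrocyclic secondary alcohol corresponding to 49 (CH–OH in place of the ketone) | C[C@H]1CC[C@@H]2[C@H](C=C[C@H]3[C@H](C)/C=C/C[C@]4(C)C=C(CO[Si](CC)(CC)CC)[C@H](C[C@@H](C)O[Si](CC)(CC)CC)C[C@]45OC(=O)C(=C5OC)C(O)[C@@]23C)C1
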